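**Plan**

- Numbering (germacranolide): carbocycle C1–C10; lactone O–C6, C7, C11(=C13H2), C12=O; C14 on C10, C15 on C4; ester oxygen on C8.
- Cuts, in retrosynthetic order: C14 enal back to a silyl ether; ring bond C1–C2 (alkenyl iodide + aldehyde); C7–C8 (stannylmethyl butenolide + C8 aldehyde); lactone C7=C11 (metathesis) and C12–O (ester); C3–C4 (Stille); C5–C6 (alkynylation); C1–C10 (iodoform/malonate).
- Forward: the C2–C7/C11–C13/C15 chain is grown linearly and closed to the butenolide (first ring). It is joined at C7–C8 to the C8–C10/C1/C14 iodo-aldehyde, and the ten-membered carbocycle is closed last at C1–C2.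
- Stereochemistry: C6 from a ligand-controlled alkynylation; C7 and C8 from C6 in the allylstannane addition (anti to the C6 substituent, open transition state); C2 from the chiral ligand on chromium. The C4=C5 geometry comes from anti-hydroalumination/iodination, the C1=C10 geometry from an (E)-β-iodoacrylic acid.
- Enabling feature: C2 is a carbinol allylic to the C1=C10 olefin of the ten-membered ring and the only stereocentre outside the C6–C7–C8 lactone triad, so an alkenyl metal at C1 adding to a C2 aldehyde closes the ring and sets that centre in one event.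

Key step: step 21

Remark: the (R,R)-ProPhenol ligand in step 2 is assumed to induce the configuration drawn; if it induces the opposite sense, its enantiomer is used and nothing else changes. For the sulfonamide ligand in step 21, the sense of induction is to be established on the first run.

**Route**

Step 1
Reactants: 1 propargyl alcohol
Product: 3 4-methoxybenzyl prop-2-ynyl ether, via sodium prop-2-yn-1-olate 2 (not isolated)
Conditions: NaH, THF, 0 °C; PMBCl, Bu4NI (cat.), 0 °C → rt
Reagents that add atoms: 4-methoxybenzyl chloride, COc1ccc(CCl)cc1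
Why: Williamson ether synthesis, the alkoxide formed with NaH (the O–H is far more acidic than the alkyne C–H) being benzylated to put the future C15 oxygen under a group that survives hydride, palladium and Lewis acid yet leaves with DDQ.

Step 2
Reactants: 3 4-methoxybenzyl prop-2-ynyl ether, 4 (E)-crotonaldehyde
Product: 6 (4S,5E)-1-(4-methoxybenzyloxy)hept-5-en-2-yn-4-ol, via methyl[3-(4-methoxybenzyloxy)prop-1-ynyl]zinc 5 (not isolated)
Conditions: Me2Zn, (R,R)-ProPhenol (10 mol %), Ph3P=O (20 mol %), toluene, 0 °C; then 4; aq NH4Cl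
Reagents that add atoms: none
Why: Zinc–ProPhenol-catalysed asymmetric alkynylation of an α,β-unsaturated aldehyde, the dinuclear zinc catalyst delivering alkynylzinc 5 in a 1,2-sense to the Re face of the aldehyde to set C6 as the (S)-carbinol, while the propenyl group is kept as the later metathesis partner that supplies C7.

Step 3
Reactants: 6 (4S,5E)-1-(4-methoxybenzyloxy)hept-5-en-2-yn-4-ol
Product: 8 (2Z,4S,5E)-2-iodo-1-(4-methoxybenzyloxy)hepta-2,5-dien-4-ol, via cyclic alkenylalanate 7 (not isolated)
Conditions: NaAlH2(OCH2CH2OMe)2 (Red-Al), THF, −20 → 0 °C; I2, THF, −78 → 0 °C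
Reagents that add atoms: iodine, II
Why: Hydroxyl-directed anti-hydroalumination of a propargylic alcohol (Corey-type Red-Al reduction) puts hydride on C5 and aluminium on C4 inside a five-membered alkoxyalanate, and iodinolysis with retention gives the (Z)-iodide in which the site reserved for C3 is cis to C6.

Step 4
Reactants: 8 (2Z,4S,5E)-2-iodo-1-(4-methoxybenzyloxy)hepta-2,5-dien-4-ol, 9 tributyl(vinyl)stannane
Product: 10 (3E,5S,6E)-3-[(4-methoxybenzyloxy)methyl]octa-1,3,6-trien-5-ol
Conditions: Pd(PPh3)4 (5 mol %), CuI (10 mol %), CsF, DMF, 45 °C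
Reagents that add atoms: none
Why: Stille coupling of an alkenyl iodide proceeds with retention at C4 and tolerates the free allylic alcohol, so the vinyl group (C3=C2) ends cis to C6 and the C15 arm trans, which is the ring-cis C4=C5 geometry of the target.

Step 5
Reactants: 10 (3E,5S,6E)-3-[(4-methoxybenzyloxy)methyl]octa-1,3,6-trien-5-ol
Product: 12 (3E,5S,6E)-3-[(4-methoxybenzyloxy)methyl]octa-3,6-diene-1,5-diol, via B-alkyl-9-BBN adduct 11 (not isolated)
Conditions: 9-BBN, THF, 0 °C → rt; NaOH, H2O2, H2O, 0 °C
Reagents that add atoms: hydrogen peroxide, OO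
Why: Hydroboration–oxidation with the bulky 9-BBN should attack only the monosubstituted terminal alkene of the triene in the anti-Markovnikov sense to give the primary C2 alcohol, leaving the trisubstituted and the 1,2-disubstituted olefins untouched.

Step 6
Reactants: 12 (3E,5S,6E)-3-[(4-methoxybenzyloxy)methyl]octa-3,6-diene-1,5-diol
Product: 13 (3E,5S,6E)-1-(tert-butyldimethylsilyloxy)-3-[(4-methoxybenzyloxy)methyl]octa-3,6-dien-5-ol
Conditions: TBSCl, imidazole, CH2Cl2, −20 °C
Reagents that add atoms: tert-butyldimethylsilyl chloride, CC(C)(C)[Si](C)(C)Cl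
Why: Kinetic silylation discriminates the unhindered primary C2 hydroxyl from the hindered doubly allylic C6 hydroxyl, the TBS ether being chosen because acid can later remove it beside the TBDPS ether at C14.

Step 7
Reactants: 13 (3E,5S,6E)-1-(tert-butyldimethylsilyloxy)-3-[(4-methoxybenzyloxy)methyl]octa-3,6-dien-5-ol, 14 2-(bromomethyl)acrylic acid
Product: 15 (3E,5S,6E)-1-(tert-butyldimethylsilyloxy)-3-[(4-methoxybenzyloxy)methyl]octa-3,6-dien-5-yl 2-(bromomethyl)acrylate
Conditions: DCC, DMAP (5 mol %), CH2Cl2, 0 °C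
Reagents that add atoms: none
Why: Steglich esterification acylates the C6 hydroxyl under neutral conditions with retention and without allylic transposition, and brings in C11, C12 and C13.

Step 8
Reactants: 15 (3E,5S,6E)-1-(tert-butyldimethylsilyloxy)-3-[(4-methoxybenzyloxy)methyl]octa-3,6-dien-5-yl 2-(bromomethyl)acrylate
Product: 16 (3E,5S,6E)-1-(tert-butyldimethylsilyloxy)-3-[(4-methoxybenzyloxy)methyl]octa-3,6-dien-5-yl 2-[(tributylstannyl)methyl]acrylate
Conditions: (Bu3Sn)2, n-BuLi, THF, 0 °C; CuBr·SMe2, −78 °C; then 15, −78 °C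
Reagents that add atoms: hexabutylditin, CCCC[Sn](CCCC)(CCCC)[Sn](CCCC)(CCCC)CCCC
Why: Displacement of the activated allylic bromide by a stannylcopper reagent is the standard entry to 2-(stannylmethyl)acrylates (the SN2 and SN2′ paths are degenerate here), and it is done before lactone formation so that no basic reagent meets the later configurationally labile butenolide.

Step 9
Reactants: 16 (3E,5S,6E)-1-(tert-butyldimethylsilyloxy)-3-[(4-methoxybenzyloxy)methyl]octa-3,6-dien-5-yl 2-[(tributylstannyl)methyl]acrylate
Product: 17 (5R)-5-[(1E)-4-(tert-butyldimethylsilyloxy)-2-[(4-methoxybenzyloxy)methyl]but-1-enyl]-3-[(tributylstannyl)methyl]furan-2(5H)-one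
Conditions: second-generation Hoveyda–Grubbs catalyst (5 mol %), toluene, 80 °C
Reagents that add atoms: none
Why: Ring-closing metathesis of an acrylate ester of an allylic alcohol to a butenolide, the ruthenium carbene loading at the propenyl group (propene is lost) and closing on the 1,1-disubstituted acrylate to form C7=C11 under neutral conditions that leave C6 untouched (its descriptor changes from S to R only because the CIP priorities change).

Step 10
Reactants: 18 diethyl allylmalonate, 19 iodoform
Product: 21 diethyl 2-allyl-2-(diiodomethyl)malonate, via sodium malonate enolate 20 (not isolated)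
Conditions: NaH, Et2O, reflux; then CHI3, reflux
Reagents that add atoms: none
Why: C-Alkylation of a malonate enolate with iodoform (the Baker–Castro protocol) installs the diiodomethyl group whose carbon becomes C1.

Step 11
Reactants: 21 diethyl 2-allyl-2-(diiodomethyl)malonate
Product: 22 (E)-2-(iodomethylene)pent-4-enoic acid
Conditions: KOH, EtOH/H2O, reflux; then aq HCl
Reagents that add atoms: potassium hydroxide, [K+].[OH-]
Why: Saponification followed by decarboxylative elimination of iodide gives the β-iodoacrylic acid with iodine trans to the carboxyl group, that is cis to the allyl chain carrying C9, which is the geometry a ring-cis C1=C10 requires.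

Step 12
Reactants: 22 (E)-2-(iodomethylene)pent-4-enoic acid
Product: 23 (E)-2-(iodomethylene)pent-4-en-1-ol
Conditions: LiAlH4, Et2O, 0 °C
Reagents that add atoms: none
Why: Hydride reduction of the acid gives the allylic C14 alcohol with the alkenyl iodide and its geometry preserved, as in the known 2-methyl analogue.

Step 13
Reactants: 23 (E)-2-(iodomethylene)pent-4-en-1-ol
Product: 24 (E)-tert-butyl[2-(iodomethylene)pent-4-enyloxy]diphenylsilane
Conditions: TBDPSCl, imidazole, CH2Cl2, rt
Reagents that add atoms: tert-butyl(chloro)diphenylsilane, CC(C)(C)[Si](Cl)(c1ccccc1)c1ccccc1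
Why: Standard silylation, the robust TBDPS ether at C14 being chosen to outlast the Lewis acid of the fragment union and the acid that later removes the TBS ether at C2.

Step 14
Reactants: 24 (E)-tert-butyl[2-(iodomethylene)pent-4-enyloxy]diphenylsilane
Product: 26 (E)-3-[(tert-butyldiphenylsilyloxy)methyl]-4-iodobut-3-enal, via vicinal diol 25 (not isolated)
Conditions: OsO4 (2 mol %), NaIO4, 2,6-lutidine, dioxane/H2O, rt
Reagents that add atoms: osmium tetroxide, O=[Os](=O)(=O)=O; sodium periodate, [Na+].[O-]I(=O)(=O)=O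
Why: Lemieux–Johnson cleavage, OsO4 dihydroxylating the electron-richer monosubstituted alkene in preference to the deactivated iodoalkene and periodate cleaving diol 25 to the C8 aldehyde under buffered conditions that should not move the β,γ-double bond into conjugation.

Step 15
Reactants: 17 (5R)-5-[(1E)-4-(tert-butyldimethylsilyloxy)-2-[(4-methoxybenzyloxy)methyl]but-1-enyl]-3-[(tributylstannyl)methyl]furan-2(5H)-one, 26 (E)-3-[(tert-butyldiphenylsilyloxy)methyl]-4-iodobut-3-enal
Product: 27 (4R,5R)-4-[(1R,3E)-3-[(tert-butyldiphenylsilyloxy)methyl]-1-hydroxy-4-iodobut-3-enyl]-5-[(1E)-4-(tert-butyldimethylsilyloxy)-2-[(4-methoxybenzyloxy)methyl]but-1-enyl]-3-methylideneoxolan-2-one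
Conditions: BF3·OEt2, CH2Cl2, −78 → −40 °C; aq NaHCO3
Reagents that add atoms: none
Why: BF3-promoted allylstannane–aldehyde addition (Hosomi–Sakurai-type SE2′, as in the 2-(stannylmethyl)acrylate route to α-methylene-γ-butyrolactones), in which the activated aldehyde attacks C7 on the lactone face opposite the C6 alkenyl group (trans-lactone, 7R) through an open antiperiplanar transition state that gives the syn C7/C8 relationship (8R), while loss of tin creates the C11=C13 methylene.

Step 16
Reactants: 27 the C8 alcohol from step 15, 28 isovaleryl chloride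
Product: 29 the C8 3-methylbutanoate of 27 (6R,7R,8R)
Conditions: pyridine, DMAP (cat.), CH2Cl2, 0 °C
Reagents that add atoms: none
Why: DMAP-catalysed acylation of the secondary C8 alcohol with the acid chloride proceeds with retention and caps the hydroxyl before it can translactonise.

Step 17
Reactants: 29 the C8 3-methylbutanoate
Product: 30 the C15 primary allylic alcohol (PMB ether of 29 removed)
Conditions: DDQ, CH2Cl2/pH 7 buffer, 0 °C
Reagents that add atoms: none
Why: Oxidative cleavage of the PMB ether with DDQ (oxidation to the benzylic oxocarbenium ion and hydrolysis) frees only the C15 hydroxyl, the silyl ethers, esters, iodoalkene and methylene lactone being inert.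

Step 18
Reactants: 30 the C15 alcohol
Product: 31 the C15 acetate
Conditions: Ac2O, pyridine, DMAP (cat.), CH2Cl2, 0 °C
Reagents that add atoms: acetic anhydride, CC(=O)OC(C)=O
Why: Standard acetylation of the primary allylic alcohol installs the C15 acetate of the target.

Step 19
Reactants: 31 the C15 acetate
Product: 32 the C2 primary alcohol (TBS ether of 31 removed)
Conditions: CSA (cat.), MeOH/CH2Cl2, 0 °C
Reagents that add atoms: none
Why: Acid-catalysed methanolysis removes the primary TBS ether much faster than the bulkier TBDPS ether and so exposes the C2 hydroxyl without touching the esters.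

Step 20
Reactants: 32 the C2 alcohol
Product: 33 seco iodo-aldehyde: trans-4,5-disubstituted 3-methylideneoxolan-2-one whose C6 carries the (1E)-2-(acetoxymethyl)-4-oxobut-1-enyl chain and whose C7 carries the (1R,3E)-3-[(tert-butyldiphenylsilyloxy)methyl]-4-iodo-1-(3-methylbutanoyloxy)but-3-enyl chain (6R,7R,8R)
Conditions: Dess–Martin periodinane, NaHCO3, CH2Cl2, 0 °C
Reagents that add atoms: none
Why: Dess–Martin oxidation under bicarbonate buffer gives the β,γ-unsaturated C2 aldehyde without acid or base strong enough to shift the C4=C5 bond, and the aldehyde is carried on at once.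

Step 21
Reactants: 33 seco iodo-aldehyde
Product: 35 (2S,6R,7R,8R)-15-acetoxy-14-(tert-butyldiphenylsilyloxy)-2-hydroxy-8-(3-methylbutanoyloxy)germacra-1(10),4,11(13)-trien-12,6-olide (both ring olefins ring-cis), via alkenylchromium dichloride 34 (not isolated)
Conditions: CrCl2 (excess), N-[2-(4-isopropyl-4,5-dihydro-1,3-oxazol-2-yl)-6-methylphenyl]methanesulfonamide (enantiomer giving the (2S) alcohol), Et3N, THF, rt; NiCl2 (1 mol % of CrCl2); 33 by syringe pump, rt, final ca. 2 mM; aq work-up
Reagents that add atoms: none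
Why: CrCl2 reduces the trace of NiCl2 to zerovalent nickel, which inserts into the C1–I bond with retention of olefin geometry and passes the alkenyl group to trivalent chromium, and the alkenylchromium 34 adds to the C2 aldehyde to give the allylic alcohol after aqueous work-up. The closest known reaction is the Nozaki–Hiyama–Kishi macrocyclisation of ω-iodoalkenyl aldehydes, run with Kishi-type chiral sulfonamide ligands on chromium. The ten-membered carbocycle closes by a 10-exo-trig addition of C1 to the aldehyde carbon under high dilution, the chain being pre-bent by the trans-disubstituted lactone and the ring-cis C4=C5 olefin. The new C2 stereocentre (S, Re-face attack) is controlled by the chiral ligand on the chromium that carries C1, because the aldehyde has no α-stereocentre and the C6–C8 triad is too remote to decide the face reliably. The step needs face selectivity at C2, retention of the C1=C10 geometry and chemoselectivity for the aldehyde: the first comes from the ligand, the second from the stereoretentive nickel-to-chromium exchange (C2 ends cis to C9), and the third from the low basicity of the organochromium, which spares lactone, acetate, isovalerate and the methylene lactone, while the very low nickel loading limits ionisation of the allylic esters.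

Step 22
Reactants: 35 macrocyclic C2 alcohol, C14 TBDPS ether
Product: 36 (2S,6R,7R,8R)-15-acetoxy-2,14-dihydroxy-8-(3-methylbutanoyloxy)germacra-1(10),4,11(13)-trien-12,6-olide
Conditions: HF·pyridine, pyridine, THF, 0 °C → rt
Reagents that add atoms: none
Why: Buffered fluoride cleavage of the silyl ether frees the C14 hydroxyl and leaves acetate, isovalerate and the methylene lactone untouched.

Step 23
Reactants: 36 macrocyclic C2,C14-diol
Product: 37 CNP0524123.1, (2S,6R,7R,8R)-15-acetoxy-2-hydroxy-8-(3-methylbutanoyloxy)-14-oxogermacra-1(10),4,11(13)-trien-12,6-olide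
Conditions: TEMPO (cat.), PhI(OAc)2, CH2Cl2, rt
Reagents that add atoms: none
Why: TEMPO/PhI(OAc)2 oxidation through the oxoammonium salt is selective for the primary allylic C14 alcohol over the secondary C2 alcohol and stops at the enal, which completes the target.

**Compound list**

1 | propargyl alcohol | C#CCO | starting material
2 | sodium prop-2-yn-1-olate | [Na+].[O-]CC#C | intermediate
3 | 4-methoxybenzyl prop-2-ynyl ether | COc1ccc(COCC#C)cc1 | intermediate
4 | (E)-crotonaldehyde | C/C=C/C=O | starting material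
5 | methyl[3-(4-methoxybenzyloxy)prop-1-ynyl]zinc | C[Zn]C#CCOCc1ccc(OC)cc1 | intermediate
6 | (4S,5E)-1-(4-methoxybenzyloxy)hept-5-en-2-yn-4-ol | O[C@H](C#CCOCc1ccc(OC)cc1)/C=C/C | intermediate
7 | sodium alkenylalanate: five-membered Al–O–C6–C5=C4 ring, two 2-methoxyethoxy groups on aluminium, (6S) | [Na+].COCCO[Al-]1(OCCOC)O[C@@H](/C=C/C)C=C1COCc2ccc(OC)cc2 | intermediate
8 | (2Z,4S,5E)-2-iodo-1-(4-methoxybenzyloxy)hepta-2,5-dien-4-ol | O[C@H](/C=C(\I)COCc1ccc(OC)cc1)/C=C/C | intermediate
9 | tributyl(vinyl)stannane | C=C[Sn](CCCC)(CCCC)CCCC | starting material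
10 | (3E,5S,6E)-3-[(4-methoxybenzyloxy)methyl]octa-1,3,6-trien-5-ol | O[C@H](/C=C(\C=C)COCc1ccc(OC)cc1)/C=C/C | intermediate
11 | 9-[(3E,5S,6E)-5-hydroxy-3-[(4-methoxybenzyloxy)methyl]octa-3,6-dienyl]-9-borabicyclo[3.3.1]nonane | O[C@H](/C=C(\CCB1C2CCCC1CCC2)COCc3ccc(OC)cc3)/C=C/C | intermediate
12 | (3E,5S,6E)-3-[(4-methoxybenzyloxy)methyl]octa-3,6-diene-1,5-diol | O[C@H](/C=C(\CCO)COCc1ccc(OC)cc1)/C=C/C | intermediate
13 | (3E,5S,6E)-1-(tert-butyldimethylsilyloxy)-3-[(4-methoxybenzyloxy)methyl]octa-3,6-dien-5-ol | O[C@H](/C=C(\CCO[Si](C)(C)C(C)(C)C)COCc1ccc(OC)cc1)/C=C/C | intermediate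
14 | 2-(bromomethyl)acrylic acid | C=C(CBr)C(=O)O | starting material
15 | (3E,5S,6E)-1-(tert-butyldimethylsilyloxy)-3-[(4-methoxybenzyloxy)methyl]octa-3,6-dien-5-yl 2-(bromomethyl)acrylate | C=C(CBr)C(=O)O[C@H](/C=C(\CCO[Si](C)(C)C(C)(C)C)COCc1ccc(OC)cc1)/C=C/C | intermediate
16 | (3E,5S,6E)-1-(tert-butyldimethylsilyloxy)-3-[(4-methoxybenzyloxy)methyl]octa-3,6-dien-5-yl 2-[(tributylstannyl)methyl]acrylate | C=C(C[Sn](CCCC)(CCCC)CCCC)C(=O)O[C@H](/C=C(\CCO[Si](C)(C)C(C)(C)C)COCc1ccc(OC)cc1)/C=C/C | intermediate
17 | (5R)-5-[(1E)-4-(tert-butyldimethylsilyloxy)-2-[(4-methoxybenzyloxy)methyl]but-1-enyl]-3-[(tributylstannyl)methyl]furan-2(5H)-one | O=C1O[C@H](/C=C(\CCO[Si](C)(C)C(C)(C)C)COCc2ccc(OC)cc2)C=C1C[Sn](CCCC)(CCCC)CCCC | intermediate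
18 | diethyl allylmalonate | C=CCC(C(=O)OCC)C(=O)OCC | starting material
19 | iodoform | IC(I)I | starting material
20 | sodium enolate of diethyl allylmalonate | [Na+].CCOC(=O)[C-](CC=C)C(=O)OCC | intermediate
21 | diethyl 2-allyl-2-(diiodomethyl)malonate | CCOC(=O)C(CC=C)(C(I)I)C(=O)OCC | intermediate
22 | (E)-2-(iodomethylene)pent-4-enoic acid | OC(=O)/C(CC=C)=C/I | intermediate
23 | (E)-2-(iodomethylene)pent-4-en-1-ol | OC/C(CC=C)=C/I | intermediate
24 | (E)-tert-butyl[2-(iodomethylene)pent-4-enyloxy]diphenylsilane | C=CC/C(CO[Si](c1ccccc1)(c1ccccc1)C(C)(C)C)=C\I | intermediate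
25 | (4E)-4-[(tert-butyldiphenylsilyloxy)methyl]-5-iodopent-4-ene-1,2-diol (racemic at the diol carbon) | OCC(O)C/C(CO[Si](c1ccccc1)(c1ccccc1)C(C)(C)C)=C\I | intermediate
26 | (E)-3-[(tert-butyldiphenylsilyloxy)methyl]-4-iodobut-3-enal | O=CC/C(CO[Si](c1ccccc1)(c1ccccc1)C(C)(C)C)=C\I | intermediate
27 | (4R,5R)-4-[(1R,3E)-3-[(tert-butyldiphenylsilyloxy)methyl]-1-hydroxy-4-iodobut-3-enyl]-5-[(1E)-4-(tert-butyldimethylsilyloxy)-2-[(4-methoxybenzyloxy)methyl]but-1-enyl]-3-methylideneoxolan-2-one (6R,7R,8R) | C=C1C(=O)O[C@H](/C=C(/COCc2ccc(OC)cc2)CCO[Si](C)(C)C(C)(C)C)[C@H]1[C@H](O)C/C(CO[Si](c2ccccc2)(c2ccccc2)C(C)(C)C)=C\I | intermediate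
28 | isovaleryl chloride (3-methylbutanoyl chloride) | CC(C)CC(=O)Cl | starting material
29 | C8 3-methylbutanoate of 27 (6R,7R,8R; C15 PMB ether, C2 TBS ether, C14 TBDPS ether) | C=C1C(=O)O[C@H](/C=C(/COCc2ccc(OC)cc2)CCO[Si](C)(C)C(C)(C)C)[C@H]1[C@H](OC(=O)CC(C)C)C/C(CO[Si](c2ccccc2)(c2ccccc2)C(C)(C)C)=C\I | intermediate
30 | C15 alcohol: 29 with the PMB ether replaced by a free hydroxyl | C=C1C(=O)O[C@H](/C=C(/CO)CCO[Si](C)(C)C(C)(C)C)[C@H]1[C@H](OC(=O)CC(C)C)C/C(CO[Si](c2ccccc2)(c2ccccc2)C(C)(C)C)=C\I | intermediate
31 | C15 acetate: 30 acetylated at the C15 hydroxyl | C=C1C(=O)O[C@H](/C=C(/COC(C)=O)CCO[Si](C)(C)C(C)(C)C)[C@H]1[C@H](OC(=O)CC(C)C)C/C(CO[Si](c2ccccc2)(c2ccccc2)C(C)(C)C)=C\I | intermediate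
32 | C2 alcohol: 31 with the TBS ether replaced by a free primary hydroxyl | C=C1C(=O)O[C@H](/C=C(/COC(C)=O)CCO)[C@H]1[C@H](OC(=O)CC(C)C)C/C(CO[Si](c2ccccc2)(c2ccccc2)C(C)(C)C)=C\I | intermediate
33 | seco iodo-aldehyde (6R,7R,8R): C2 aldehyde, (E)-C1 alkenyl iodide, C15 acetate, C8 3-methylbutanoate, C14 TBDPS ether | C=C1C(=O)O[C@H](/C=C(/COC(C)=O)CC=O)[C@H]1[C@H](OC(=O)CC(C)C)C/C(CO[Si](c2ccccc2)(c2ccccc2)C(C)(C)C)=C\I | intermediate
34 | alkenylchromium dichloride: 33 with CrCl2 (trivalent chromium) in place of iodine on C1 | C=C1C(=O)O[C@H](/C=C(/COC(C)=O)CC=O)[C@H]1[C@H](OC(=O)CC(C)C)C/C(CO[Si](c2ccccc2)(c2ccccc2)C(C)(C)C)=C\[Cr](Cl)Cl | intermediate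
35 | (2S,6R,7R,8R)-15-acetoxy-14-(tert-butyldiphenylsilyloxy)-2-hydroxy-8-(3-methylbutanoyloxy)germacra-1(10),4,11(13)-trien-12,6-olide | C=C1C(=O)O[C@@H]2/C=C(/COC(C)=O)C[C@H](O)/C=C(/CO[Si](c3ccccc3)(c3ccccc3)C(C)(C)C)C[C@@H](OC(=O)CC(C)C)[C@@H]12 | intermediate
36 | (2S,6R,7R,8R)-15-acetoxy-2,14-dihydroxy-8-(3-methylbutanoyloxy)germacra-1(10),4,11(13)-trien-12,6-olide | C=C1C(=O)O[C@@H]2/C=C(/COC(C)=O)C[C@H](O)/C=C(/CO)C[C@@H](OC(=O)CC(C)C)[C@@H]12 | intermediate
37 | CNP0524123.1, (2S,6R,7R,8R)-15-acetoxy-2-hydroxy-8-(3-methylbutanoyloxy)-14-oxogermacra-1(10),4,11(13)-trien-12,6-olide | C=C1C(=O)O[C@@H]2/C=C(/COC(C)=O)C[C@H](O)/C=C(/C=O)C[C@@H](OC(=O)CC(C)C)[C@@H]12 | target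

**Step count and risks**

Total: 23 steps. Longest linear sequence: 18 steps (steps 1–9, then 15–23). The iodo-aldehyde branch is 5 steps (10–14).

Steps most likely to fail:

1. Step 21. The ligated alkenylchromium may not discriminate the two faces of the C2 aldehyde well enough in the strained ten-membered transition state, and intermolecular coupling may compete with ring closure. Fallback: set out from 33 and close the ring under the same nickel/chromium conditions with an achiral bipyridine ligand. The unwanted C2-epimeric macrocyclic alcohol F1, alone or mixed with 35, is oxidised with MnO2 to the macrocyclic C2 ketone F2. F2 is then reduced with (R)-2-methyl-CBS-oxazaborolidine and catecholborane at −78 °C, the alkenyl group acting as the large substituent, which returns to the route at 35. Stereocontrol is thereby moved from the C–C bond formation to a reagent-controlled ketone reduction.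

2. Step 15. The electron-poor allylstannane may add sluggishly, and the open transition state may not favour the syn C7/C8 relationship strongly enough, so that the C8 configuration is eroded. Fallback: set out from 17 and 26 but transmetalate 17 with InCl3 (EtOAc, −78 °C → rt), so that an allylindium adds through a closed chair transition state. This should give the C8-epimeric alcohol F3 as the main adduct. Mitsunobu esterification of F3 with isovaleric acid (PPh3, DIAD, toluene, 0 °C) then inverts C8 and rejoins the route at 29.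

3. Step 9. Ring closure at the hindered 1,1-disubstituted olefin bearing the stannylmethyl group may be slow, letting catalyst decomposition and protodestannylation take over. Fallback: set out from 15 and run the metathesis on the bromide first, which the ruthenium carbene tolerates, to give the (5R)-3-(bromomethyl)butenolide F4. Bromide is then displaced with Bu3SnCu at −78 °C, a non-basic reagent, which returns to the route at 17.

Further compounds
F1 | step 21 | C2-epimeric macrocyclic alcohol, the (2R)-epimer of 35 | C=C1C(=O)O[C@@H]2/C=C(/COC(C)=O)C[C@@H](O)/C=C(/CO[Si](c3ccccc3)(c3ccccc3)C(C)(C)C)C[C@@H](OC(=O)CC(C)C)[C@@H]12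
F2 | step 21 | macrocyclic C2 ketone, the 2-oxo analogue of 35 | C=C1C(=O)O[C@@H]2/C=C(/COC(C)=O)CC(=O)/C=C(/CO[Si](c3ccccc3)(c3ccccc3)C(C)(C)C)C[C@@H](OC(=O)CC(C)C)[C@@H]12
F3 | step 15 | C8-epimeric alcohol, the (8S)-epimer of 27 | C=C1C(=O)O[C@H](/C=C(/COCc2ccc(OC)cc2)CCO[Si](C)(C)C(C)(C)C)[C@H]1[C@@H](O)C/C(CO[Si](c2ccccc2)(c2ccccc2)C(C)(C)C)=C\I
F4 | step 9 | (5R)-3-(bromomethyl)-5-[(1E)-4-(tert-butyldimethylsilyloxy)-2-[(4-methoxybenzyloxy)methyl]but-1-enyl]furan-2(5H)-one | O=C1O[C@H](/C=C(\CCO[Si](C)(C)C(C)(C)C)COCc2ccc(OC)cc2)C=C1CBr
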